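**Retrosynthetic overview**
1. Numbering used: indane C1 (benzylidene carbon), C2 (bears ring B, 3,5-dihydroxyphenyl), C3 (bears ring C, 2,4-dihydroxyphenyl); ring A is the fused resorcinol ring (C3a to C7a, oxygens on C4 and C6), ring D the guaiacyl ring.
2. Target 21 ⇒ perbenzyl ether 20 ⇒ (Ramberg–Bäcklund, C1=CH–ring D) sulfone 17 ⇒ sulfide 15, so ring D arrives as thiol 12 on C1.
3. 15 ⇒ open-chain ortho-hydroxybenzhydrol 9 by cutting the C2–C3 bond of the five-membered ring (and the C1–S bond): one operation closes the carbocycle and a temporary O–C1 bridge from ring C, then trades the bridge for the thiol.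
4. Enabling feature: C3 lies between ring C, whose ortho hydroxyl turns it into an ortho-quinone methide, and C3a of ring A, which is ortho/para to the C4 and C6 oxygens; the (E)-stilbene C1=C2 sits on the neighbouring C7a, so C2 can reach C3 and the ring C oxygen can reach C1.
5. 9 ⇒ aryl bromide 5 (from 1 via 2 and from 3 via 4, Horner–Wadsworth–Emmons) plus salicylaldehyde 6; all aromatic rings are bought, and the five-membered ring (with its transient six-membered oxygen bridge) is the only ring made.

Key step: step 6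

The catalyst enantiomer is chosen to deliver the C3 configuration of the target.

Step 1
Reactants: 1 3,5-bis(benzyloxy)benzaldehyde
Product: 2 2-bromo-3,5-bis(benzyloxy)benzaldehyde
Conditions: NBS (1.0 equiv), MeCN, 0 °C to rt, dark
Reagents that add atoms: N-bromosuccinimide, O=C1CCC(=O)N1Br
Why: Electrophilic aromatic bromination should occur at C2, para to one benzyloxy group and ortho to the other, the position that reacts in 3,5-dialkoxybenzaldehydes, rather than at the crowded carbon between the two ethers.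

Step 2
Reactants: 3 3,5-bis(benzyloxy)benzyl bromide
Product: 4 diethyl [3,5-bis(benzyloxy)benzyl]phosphonate
Conditions: P(OEt)3, neat, 130 °C
Reagents that add atoms: triethyl phosphite, CCOP(OCC)OCC
Why: Michaelis–Arbuzov reaction of a primary benzylic bromide, driven by loss of bromoethane.

Step 3
Reactants: 2 2-bromo-3,5-bis(benzyloxy)benzaldehyde; 4 diethyl [3,5-bis(benzyloxy)benzyl]phosphonate
Product: 5 (E)-1-bromo-2,4-bis(benzyloxy)-6-[2-(3,5-bis(benzyloxy)phenyl)ethenyl]benzene
Conditions: KOtBu, THF, 0 °C to rt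
Reagents that add atoms: none
Why: Horner–Wadsworth–Emmons olefination of a benzylic phosphonate with an aryl aldehyde should give the (E)-stilbene, the geometry that later keeps ring B away from C3.

Step 4
Reactants: 5 (E)-1-bromo-2,4-bis(benzyloxy)-6-[2-(3,5-bis(benzyloxy)phenyl)ethenyl]benzene; 6 4-(benzyloxy)-2-hydroxybenzaldehyde
Product: 9 racemic {2,4-bis(benzyloxy)-6-[(E)-2-(3,5-bis(benzyloxy)phenyl)ethenyl]phenyl}[4-(benzyloxy)-2-hydroxyphenyl]methanol, via aryllithium 7 (not isolated), via sodium phenoxide 8 (not isolated)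
Conditions: 5, n-BuLi, THF, -78 °C; 6, NaH, THF, 0 °C; combine at -78 °C, then to 0 °C; H2O; silica deactivated by Et3N
Reagents that add atoms: none
Why: Bromine–lithium exchange at -78 °C is faster than addition to the stilbene, and the aryllithium should add 1,2 to the aldehyde whose phenol is masked as its sodium phenoxide; the carbinol centre forms as a racemate and is erased in step 6.

Step 5
Reactants: 10 4-(benzyloxy)-3-methoxybenzyl alcohol
Product: 12 [4-(benzyloxy)-3-methoxyphenyl]methanethiol, via isothiouronium chloride 11 (not isolated)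
Conditions: thiourea, HCl (aq), acetone, 50 °C; then NaOH (aq), reflux, N2; HCl to pH 4
Reagents that add atoms: thiourea, NC(N)=S
Why: The para-alkoxybenzylic alcohol should alkylate thiourea on sulfur under acid (SN1-type), and alkaline hydrolysis of the isothiouronium salt releases the thiol.

Step 6
Reactants: 9 racemic ortho-hydroxybenzhydrol; 12 [4-(benzyloxy)-3-methoxyphenyl]methanethiol
Product: 15 4,6-bis(benzyloxy)-2-[3,5-bis(benzyloxy)phenyl]-3-[4-(benzyloxy)-2-hydroxyphenyl]-1-{[4-(benzyloxy)-3-methoxybenzyl]sulfanyl}indane (2,3-trans; C2 and C3 arranged as in the target; both C1 epimers), via ortho-quinone methide 13 (not isolated), via bridged ether 14 (not isolated)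
Conditions: 3,3'-bis(2,4,6-triisopropylphenyl)-1,1'-binaphthyl-2,2'-diyl N-triflylphosphoramide (5 mol%, the enantiomer that delivers 15), 4 Å MS, toluene, -40 to -20 °C; then 12 (5 equiv), CF3SO3H (10 mol%), CH2Cl2, -40 °C; Et3N
Reagents that add atoms: none
Why: Proposed new method: the chiral acid should dehydrate 9 to ortho-quinone methide 13, held by hydrogen bonds in the phosphoramide pocket; alkene carbon C2 then attacks methide carbon C3 and the ring C oxygen collapses onto the benzylic cation at C1 to give bridged ether 14 (a stepwise formal (4+2) cycloaddition), after which CF3SO3H reopens the C1–O bond and thiol 12 captures C1. The closest known reaction types are the chiral N-triflylphosphoramide-catalysed addition of styrenes to ortho-quinone methides from ortho-hydroxybenzhydrols (giving 2,4-diarylchromans) and the acid-mediated cation–olefin closure of O-methylated 2-(diarylcarbinol)stilbenes with thiol capture; the intramolecular, bridged and enantioselective combination is new. The five-membered carbocycle closes 5-endo-trig through the C2–C3 bond, and the temporary six-membered oxygen bridge closes by 6-endo capture of the C1 cation by the phenol oxygen. C3 is set by the catalyst, which shields one face of the bound methide; C2 follows from the (E)-alkene through the open transition state that places ring B trans to ring C (the cis arrangement would push ring B into the oxygen bridge); C1 is temporary and is erased in step 9. The step needs alkene attack on C3 in preference to Friedel–Crafts attack by ring B and to uncatalysed ionisation, which the (E) geometry (ring B held away from C3) and ionisation only on the chiral acid at low temperature should secure. In the thiolysis the excess thiol should trap the C1 cation faster than it loses the C2 proton or fragments back, so C2 and C3 are not scrambled.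

Step 7
Reactants: 15 sulfide phenol
Product: 16 4,6-bis(benzyloxy)-2-[3,5-bis(benzyloxy)phenyl]-3-[2,4-bis(benzyloxy)phenyl]-1-{[4-(benzyloxy)-3-methoxybenzyl]sulfanyl}indane (C2 and C3 as in 15)
Conditions: BnBr, K2CO3, DMF, rt
Reagents that add atoms: benzyl bromide, BrCc1ccccc1
Why: Williamson etherification of the one free phenol (the phenoxide far outpaces the dialkyl sulfide as nucleophile) removes the only group that would interfere with the halogenating conditions of step 9.

Step 8
Reactants: 16 perbenzylated sulfide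
Product: 17 the corresponding sulfone (C1–SO2–CH2–ring D; C2 and C3 unchanged)
Conditions: mCPBA (2.2 equiv), CH2Cl2, 0 °C to rt
Reagents that add atoms: 3-chloroperoxybenzoic acid, OOC(=O)c1cccc(Cl)c1
Why: Peracid oxidation of a dialkyl sulfide to the sulfone; no alkene is present at this stage and the stereocentres are not touched.

Step 9
Reactants: 17 sulfone
Product: 20 (E)-1-[4-(benzyloxy)-3-methoxybenzylidene]-4,6-bis(benzyloxy)-2-[3,5-bis(benzyloxy)phenyl]-3-[2,4-bis(benzyloxy)phenyl]indane (C2 and C3 as in the target), via α-chlorosulfone 18 (not isolated), via episulfone 19 (not isolated)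
Conditions: KOH, CCl4, t-BuOH/H2O, 80 °C
Reagents that add atoms: none
Why: Ramberg–Bäcklund reaction with in situ chlorination: the double bond can only form between C1 and the ring D methylene, so the exocyclic position is fixed; the (E) geometry is expected as for closely related 1-benzylidene-2,3-diarylindanes, because the (Z) isomer would push ring D against the peri hydrogen on C7, and C2 and C3 are not alpha to the sulfone and should keep their configuration.

Step 10
Reactants: 20 perbenzylated alkene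
Product: 21 (1E,2S,3S)-2-(3,5-dihydroxyphenyl)-3-(2,4-dihydroxyphenyl)-1-[(4-hydroxy-3-methoxyphenyl)methylidene]-2,3-dihydro-1H-indene-4,6-diol (target)
Conditions: BCl3, pentamethylbenzene, CH2Cl2, -78 °C; then H2O
Reagents that add atoms: none
Why: BCl3-mediated cleavage of aryl benzyl ethers with pentamethylbenzene as a non-basic benzyl cation scavenger is a known way to remove benzyl groups at -78 °C while leaving aryl methyl ethers and alkenes intact, so the guaiacyl OMe, the benzylidene and both stereocentres should survive.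

**Compound list**
1 | 3,5-bis(benzyloxy)benzaldehyde | O=Cc1cc(OCc2ccccc2)cc(OCc2ccccc2)c1 | starting material
2 | 2-bromo-3,5-bis(benzyloxy)benzaldehyde | O=Cc1cc(OCc2ccccc2)cc(OCc2ccccc2)c1Br | intermediate
3 | 3,5-bis(benzyloxy)benzyl bromide | BrCc1cc(OCc2ccccc2)cc(OCc2ccccc2)c1 | starting material
4 | diethyl [3,5-bis(benzyloxy)benzyl]phosphonate | CCOP(=O)(OCC)Cc1cc(OCc2ccccc2)cc(OCc2ccccc2)c1 | intermediate
5 | (E)-1-bromo-2,4-bis(benzyloxy)-6-[2-(3,5-bis(benzyloxy)phenyl)ethenyl]benzene | Brc1c(OCc2ccccc2)cc(OCc2ccccc2)cc1/C=C/c1cc(OCc2ccccc2)cc(OCc2ccccc2)c1 | intermediate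
6 | 4-(benzyloxy)-2-hydroxybenzaldehyde | O=Cc1ccc(OCc2ccccc2)cc1O | starting material
7 | aryllithium from 5 (Li in place of Br) | [Li]c1c(OCc2ccccc2)cc(OCc2ccccc2)cc1/C=C/c1cc(OCc2ccccc2)cc(OCc2ccccc2)c1 | intermediate
8 | sodium 5-(benzyloxy)-2-formylphenoxide | [Na+].[O-]c1cc(OCc2ccccc2)ccc1C=O | intermediate
9 | racemic {2,4-bis(benzyloxy)-6-[(E)-2-(3,5-bis(benzyloxy)phenyl)ethenyl]phenyl}[4-(benzyloxy)-2-hydroxyphenyl]methanol | OC(c1ccc(OCc2ccccc2)cc1O)c1c(OCc2ccccc2)cc(OCc2ccccc2)cc1/C=C/c1cc(OCc2ccccc2)cc(OCc2ccccc2)c1 | intermediate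
10 | 4-(benzyloxy)-3-methoxybenzyl alcohol | OCc1ccc(OCc2ccccc2)c(OC)c1 | starting material
11 | S-[4-(benzyloxy)-3-methoxybenzyl]isothiouronium chloride | NC(=[NH2+])SCc1ccc(OCc2ccccc2)c(OC)c1.[Cl-] | intermediate
12 | [4-(benzyloxy)-3-methoxyphenyl]methanethiol | SCc1ccc(OCc2ccccc2)c(OC)c1 | intermediate
13 | ortho-quinone methide of ring C (methide carbon = future C3, attached to ring A) | O=C1C=C(OCc2ccccc2)C=CC1=Cc1c(OCc2ccccc2)cc(OCc2ccccc2)cc1/C=C/c1cc(OCc2ccccc2)cc(OCc2ccccc2)c1 | intermediate
14 | bridged ether: ring C oxygen bonded to C1, cis to ring C on C3; ring B on C2 trans to ring C | O4[C@@H]2c3cc(OCc5ccccc5)cc(OCc5ccccc5)c3[C@H](c3ccc(OCc5ccccc5)cc34)[C@H]2c2cc(OCc5ccccc5)cc(OCc5ccccc5)c2 | intermediate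
15 | sulfide phenol: 4,6-bis(benzyloxy)-2-[3,5-bis(benzyloxy)phenyl]-3-[4-(benzyloxy)-2-hydroxyphenyl]-1-{[4-(benzyloxy)-3-methoxybenzyl]sulfanyl}indane, 2,3-trans, C1 epimers | COc1cc(CSC2c3cc(OCc4ccccc4)cc(OCc4ccccc4)c3[C@H](c3ccc(OCc4ccccc4)cc3O)[C@H]2c2cc(OCc4ccccc4)cc(OCc4ccccc4)c2)ccc1OCc1ccccc1 | intermediate
16 | perbenzylated sulfide (ring C 2-OH benzylated) | COc1cc(CSC2c3cc(OCc4ccccc4)cc(OCc4ccccc4)c3[C@H](c3ccc(OCc4ccccc4)cc3OCc3ccccc3)[C@H]2c2cc(OCc4ccccc4)cc(OCc4ccccc4)c2)ccc1OCc1ccccc1 | intermediate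
17 | sulfone of 16 | COc1cc(CS(=O)(=O)C2c3cc(OCc4ccccc4)cc(OCc4ccccc4)c3[C@H](c3ccc(OCc4ccccc4)cc3OCc3ccccc3)[C@H]2c2cc(OCc4ccccc4)cc(OCc4ccccc4)c2)ccc1OCc1ccccc1 | intermediate
18 | α-chlorosulfone (Cl on the ring D methine) | COc1cc(C(Cl)S(=O)(=O)C2c3cc(OCc4ccccc4)cc(OCc4ccccc4)c3[C@H](c3ccc(OCc4ccccc4)cc3OCc3ccccc3)[C@H]2c2cc(OCc4ccccc4)cc(OCc4ccccc4)c2)ccc1OCc1ccccc1 | intermediate
19 | episulfone spiro-fused at C1 | COc1cc(C5S(=O)(=O)C52c3cc(OCc4ccccc4)cc(OCc4ccccc4)c3[C@H](c3ccc(OCc4ccccc4)cc3OCc3ccccc3)[C@H]2c2cc(OCc4ccccc4)cc(OCc4ccccc4)c2)ccc1OCc1ccccc1 | intermediate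
20 | heptabenzyl ether of the target, (E)-benzylidene | COc1cc(/C=C2/c3cc(OCc4ccccc4)cc(OCc4ccccc4)c3[C@H](c3ccc(OCc4ccccc4)cc3OCc3ccccc3)[C@H]2c2cc(OCc4ccccc4)cc(OCc4ccccc4)c2)ccc1OCc1ccccc1 | intermediate
21 | (1E,2S,3S)-2-(3,5-dihydroxyphenyl)-3-(2,4-dihydroxyphenyl)-1-[(4-hydroxy-3-methoxyphenyl)methylidene]-2,3-dihydro-1H-indene-4,6-diol | COc1cc(/C=C2/c3cc(O)cc(O)c3[C@H](c3ccc(O)cc3O)[C@H]2c2cc(O)cc(O)c2)ccc1O | target

**Step count and risks**
Total steps: 10. Longest linear sequence: 8 (steps 1, 3, 4, 6, 7, 8, 9, 10).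

Step 6 (proposed new method). What may go wrong: uncatalysed ionisation of 9 erodes enantiofacial control, or the oxygen bridge re-closes in competition with thiol capture. Fallback with known chemistry: setting out from 9 and 12, the closure is run with CF3CO2H in CH2Cl2 at -30 °C in the presence of 12 (achiral acid-mediated cation–olefin cyclisation with thiol capture). This should give the racemate, that is 15 together with the mirror-image sulfide F1. Esterification of the free phenol with N-Boc-L-phenylalanine (EDC, DMAP, CH2Cl2) should give two diastereomers, the Boc-phenylalanine ester of 15 F2 and the Boc-phenylalanine ester of the mirror-image sulfide F3, to be separated by chromatography or crystallisation. K2CO3 in MeOH then cleaves F2 and the route is rejoined at 15.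

Step 9. What may go wrong: dichlorocarbene formed from CCl4 adds to the new electron-rich alkene, or the sulfone is chlorinated more than once. Fallback: setting out from 9, step 6 is run with 1-phenyl-1H-tetrazole-5-thiol in place of 12 to give the tetrazolyl sulfide phenol F4. Benzylation as in step 7 gives the benzylated tetrazolyl sulfide F5, and oxidation (H2O2, (NH4)6Mo7O24, EtOH) gives the tetrazolyl sulfone F6. Julia–Kocienski olefination of F6 with 4-(benzyloxy)-3-methoxybenzaldehyde (KN(SiMe3)2, THF, -78 °C) comes back to the route at 20.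

Step 4. What may go wrong: proton transfer from incompletely deprotonated phenol quenches the aryllithium, addition to the electron-rich phenoxide aldehyde is slow, or the benzhydrol ionises during isolation. Fallback with inverted roles: setting out from 5, bromine–lithium exchange and a DMF quench give the ring A aldehyde F7. Ortho-selective hydroxyalkylation of bromomagnesium 3-(benzyloxy)phenoxide F8 (from 3-(benzyloxy)phenol and EtMgBr, toluene, rt) by F7 should take place para to the benzyloxy group and comes back to the route at 9.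

**Further compounds**
F1 | step 6 | mirror-image sulfide (enantiomer of 15 at C2 and C3; C1 epimers) | COc1cc(CSC2c3cc(OCc4ccccc4)cc(OCc4ccccc4)c3[C@@H](c3ccc(OCc4ccccc4)cc3O)[C@@H]2c2cc(OCc4ccccc4)cc(OCc4ccccc4)c2)ccc1OCc1ccccc1
F2 | step 6 | N-Boc-L-phenylalanine aryl ester of 15 | COc1cc(CSC2c3cc(OCc4ccccc4)cc(OCc4ccccc4)c3[C@H](c3ccc(OCc4ccccc4)cc3OC(=O)[C@H](Cc3ccccc3)NC(=O)OC(C)(C)C)[C@H]2c2cc(OCc4ccccc4)cc(OCc4ccccc4)c2)ccc1OCc1ccccc1
F3 | step 6 | N-Boc-L-phenylalanine aryl ester of the mirror-image sulfide | COc1cc(CSC2c3cc(OCc4ccccc4)cc(OCc4ccccc4)c3[C@@H](c3ccc(OCc4ccccc4)cc3OC(=O)[C@H](Cc3ccccc3)NC(=O)OC(C)(C)C)[C@@H]2c2cc(OCc4ccccc4)cc(OCc4ccccc4)c2)ccc1OCc1ccccc1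
F4 | step 9 | tetrazolyl sulfide phenol (1-phenyl-1H-tetrazol-5-ylsulfanyl on C1; otherwise as 15) | c1ccccc1-n1nnnc1SC2c3cc(OCc4ccccc4)cc(OCc4ccccc4)c3[C@H](c3ccc(OCc4ccccc4)cc3O)[C@H]2c2cc(OCc4ccccc4)cc(OCc4ccccc4)c2
F5 | step 9 | benzylated tetrazolyl sulfide | c1ccccc1-n1nnnc1SC2c3cc(OCc4ccccc4)cc(OCc4ccccc4)c3[C@H](c3ccc(OCc4ccccc4)cc3OCc3ccccc3)[C@H]2c2cc(OCc4ccccc4)cc(OCc4ccccc4)c2
F6 | step 9 | tetrazolyl sulfone | c1ccccc1-n1nnnc1S(=O)(=O)C2c3cc(OCc4ccccc4)cc(OCc4ccccc4)c3[C@H](c3ccc(OCc4ccccc4)cc3OCc3ccccc3)[C@H]2c2cc(OCc4ccccc4)cc(OCc4ccccc4)c2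
F7 | step 4 | ring A aldehyde: 2,4-bis(benzyloxy)-6-[(E)-2-(3,5-bis(benzyloxy)phenyl)ethenyl]benzaldehyde | O=Cc1c(OCc2ccccc2)cc(OCc2ccccc2)cc1/C=C/c1cc(OCc2ccccc2)cc(OCc2ccccc2)c1
F8 | step 4 | bromomagnesium 3-(benzyloxy)phenoxide | Br[Mg]Oc1cccc(OCc2ccccc2)c1
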